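The route rests on disconnecting C1–C15 and C14–O together. In the target, C15 and C16 of the lactone ring hang from O2 and C1, and the adjacent ring carbon C14 bears oxygen; a bromoacetal on O2 therefore delivers a C15 radical that adds 5-exo to a C1=C14 alkene of the fourteen-membered ring, and the C14 radical is captured by dioxygen. One operation closes the five-membered lactol ring, forms both bonds and sets C1 and C14. The precursor is the (2S,3R,4R)-epoxy macrocycle with E alkenes at C1=C14, C7=C8 and C11=C12 and a 2-bromo-1-(4-methoxybenzyloxy)ethyl acetal on O2, built from farnesol by vinylation, directed epoxidation and ring-closing metathesis.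

Key step: step 12

Remark: ring carbons are numbered as in cembrane (C2 bears the lactone oxygen O2, C3–C4 the epoxide, C14 the acetoxy group; C15, C16 and C17 are the lactone α-carbon, the carbonyl carbon and the exocyclic methylene carbon); the acetal carbon C16 is carried as a mixture of epimers until it is oxidized, and 4-methoxybenzyl vinyl ether is assumed not to be a stock chemical and is made in step 10.

Step 1
Reactants: 1 (2E,6E)-farnesol
Product: 2 tert-butyldiphenylsilyl ether of 1
Conditions: TBDPSCl, imidazole, CH2Cl2, 0 °C to rt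
Reagents that add atoms: tert-butyl(chloro)diphenylsilane, CC(C)(C)[Si](Cl)(c1ccccc1)c1ccccc1
Why: Silylation of the primary allylic hydroxyl gives an ether that should withstand the selenium oxidation, the Appel bromination and the Grignard coupling that follow.

Step 2
Reactants: 2 tert-butyldiphenylsilyl ether of 1
Product: 3 (2E,6E,10E)-12-(tert-butyldiphenylsilyloxy)-2,6,10-trimethyldodeca-2,6,10-trien-1-ol
Conditions: SeO2 (0.3 equiv), t-BuOOH (3 equiv), salicylic acid (0.1 equiv), CH2Cl2, rt, stopped at partial conversion
Reagents that add atoms: selenium dioxide, O=[Se]=O; tert-butyl hydroperoxide, CC(C)(C)OO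
Why: Catalytic Riley oxidation (ene reaction, then [2,3]-sigmatropic shift) should attack the terminal, most electron-rich trisubstituted alkene at its (E)-methyl group and give the (E)-allylic alcohol, the alkene next to the silyloxy group being deactivated.

Step 3
Reactants: 3 (2E,6E,10E)-12-(tert-butyldiphenylsilyloxy)-2,6,10-trimethyldodeca-2,6,10-trien-1-ol
Product: 4 (2E,6E,10E)-12-bromo-1-(tert-butyldiphenylsilyloxy)-3,7,11-trimethyldodeca-2,6,10-triene
Conditions: CBr4, PPh3, CH2Cl2, 0 °C
Reagents that add atoms: tetrabromomethane, BrC(Br)(Br)Br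
Why: The Appel reaction converts the primary allylic alcohol into the bromide under neutral conditions that leave the silyl ether and the alkene geometry intact.

Step 4
Reactants: 4 (2E,6E,10E)-12-bromo-1-(tert-butyldiphenylsilyloxy)-3,7,11-trimethyldodeca-2,6,10-triene; 5 vinylmagnesium bromide
Product: 6 (2E,6E,10E)-1-(tert-butyldiphenylsilyloxy)-3,7,11-trimethyltetradeca-2,6,10,13-tetraene
Conditions: 5 (1.5 equiv), CuI (10 mol%), THF, −40 to 0 °C
Reagents that add atoms: none
Why: Copper-catalysed allylic substitution with a vinyl Grignard reagent should occur at the unhindered primary carbon (SN2 rather than SN2′), which attaches C14 and its terminal methylene to C13 with the E geometry of C11=C12 retained.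

Step 5
Reactants: 6 (2E,6E,10E)-1-(tert-butyldiphenylsilyloxy)-3,7,11-trimethyltetradeca-2,6,10,13-tetraene
Product: 7 (2E,6E,10E)-3,7,11-trimethyltetradeca-2,6,10,13-tetraen-1-ol
Conditions: Bu4NF, THF, rt
Reagents that add atoms: none
Why: Fluoride-mediated desilylation frees the primary allylic alcohol without affecting the skipped diene.

Step 6
Reactants: 7 (2E,6E,10E)-3,7,11-trimethyltetradeca-2,6,10,13-tetraen-1-ol
Product: 8 (2E,6E,10E)-3,7,11-trimethyltetradeca-2,6,10,13-tetraenal
Conditions: MnO2 (activated, excess), CH2Cl2, rt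
Reagents that add atoms: none
Why: MnO2 oxidation is selective for the allylic alcohol and should give the enal without touching the isolated alkenes or the E geometry.

Step 7
Reactants: 8 (2E,6E,10E)-3,7,11-trimethyltetradeca-2,6,10,13-tetraenal; 5 vinylmagnesium bromide
Product: 10 (3S,4E,8E,12E)-5,9,13-trimethylhexadeca-1,4,8,12,15-pentaen-3-ol, via divinylzinc 9 (not isolated)
Conditions: 5 (2.4 equiv), ZnCl2 (1.2 equiv), Et2O, 0 °C; 1,4-dioxane, filtration of magnesium salts; then 8, (−)-MIB [(2S)-3-exo-morpholinoisoborneol, 5 mol%], toluene, −20 to 0 °C; aq NH4Cl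
Reagents that add atoms: none
Why: Amino-alcohol-catalysed enantioselective addition of a diorganozinc to an aldehyde should deliver the vinyl group to the Si face of the enal and set C2 as S (the ligand enantiomer fixes the sense), while removal of the magnesium salts suppresses the racemic background addition.

Step 8
Reactants: 10 (3S,4E,8E,12E)-5,9,13-trimethylhexadeca-1,4,8,12,15-pentaen-3-ol
Product: 11 (1S)-1-{(2R,3R)-3-[(3E,7E)-4,8-dimethylundeca-3,7,10-trien-1-yl]-3-methyloxiran-2-yl}prop-2-en-1-ol
Conditions: VO(acac)2 (5 mol%), t-BuOOH (1.3 equiv, in decane), CH2Cl2, 0 °C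
Reagents that add atoms: tert-butyl hydroperoxide, CC(C)(C)OO
Why: Hydroxyl-directed vanadium-catalysed epoxidation should deliver oxygen only to the adjacent electron-rich C3=C4 alkene, and allylic 1,3-strain between the C4 methyl group (cis to C2) and the vinyl group makes the threo epoxy alcohol (3R,4R beside 2S) the expected major isomer, the minor erythro isomer being removed by chromatography.

Step 9
Reactants: 11 (1S)-1-{(2R,3R)-3-[(3E,7E)-4,8-dimethylundeca-3,7,10-trien-1-yl]-3-methyloxiran-2-yl}prop-2-en-1-ol
Product: 12 (2S,3R,4R)-3,4-epoxy-15,16,17-trinorcembra-1(14)E,7E,11E-trien-2-ol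
Conditions: second-generation Grubbs catalyst (10 mol%, two portions), 1,4-benzoquinone (20 mol%), CH2Cl2 (1 mM), 40 °C
Reagents that add atoms: none
Why: Ring-closing metathesis of the two monosubstituted alkenes closes the fourteen-membered ring at C1=C14 with loss of ethylene; the trisubstituted alkenes cannot compete because closure onto them would place an E alkene or a trans-fused oxirane in a seven-membered ring, high dilution suppresses oligomers, benzoquinone suppresses alkene migration, and the E alkene should predominate under thermodynamic control.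

Step 10
Reactants: 13 4-methoxybenzyl alcohol; 14 ethyl vinyl ether
Product: 15 4-methoxybenzyl vinyl ether
Conditions: Pd(OAc)2 (2 mol%), 1,10-phenanthroline (2 mol%), 14 (20 equiv), CH2Cl2, rt
Reagents that add atoms: none
Why: Palladium-catalysed transfer vinylation (transetherification) moves the vinyl group from the excess ethyl vinyl ether to the primary benzylic alcohol.

Step 11
Reactants: 12 (2S,3R,4R)-3,4-epoxy-15,16,17-trinorcembra-1(14)E,7E,11E-trien-2-ol; 15 4-methoxybenzyl vinyl ether
Product: 16 O2-[2-bromo-1-(4-methoxybenzyloxy)ethyl] acetal of 12, (2S,3R,4R), both epimers at C16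
Conditions: 15 (3 equiv), NBS (1.5 equiv, portionwise), CH2Cl2, −40 to 0 °C
Reagents that add atoms: N-bromosuccinimide, O=C1CCC(=O)N1Br
Why: Ueno–Stork haloacetalization: NBS should brominate the electron-rich enol ether far faster than the ring alkenes and the C2 hydroxyl captures the oxocarbenium ion, which places C15 and C16 on O2 as a 4-methoxybenzyl acetal that can later be unmasked oxidatively, without the aqueous acid that would endanger the epoxide.

Step 12
Reactants: 16 O2-[2-bromo-1-(4-methoxybenzyloxy)ethyl] acetal of 12
Product: 18 (1R,2S,3R,4R,14S,7E,11E)-3,4-epoxy-14-hydroxy-16-(4-methoxybenzyloxy)-2,16-epoxy-17-norcembra-7,11-diene (lactol 4-methoxybenzyl ether, both epimers at C16), via C14 hydroperoxide 17 (not isolated)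
Conditions: Co(salen) (10 mol%), NaBH4 (3 equiv), NaOH (1 equiv), EtOH/THF, slow stream of air, 40 °C
Reagents that add atoms: dioxygen (air), O=O
Why: Monovalent cobalt, generated from Co(salen) and NaBH4, takes bromide from 16 by electron transfer and leaves the primary C15 radical, which adds to C1 of the C1=C14 alkene and so closes the five-membered lactol ring (O2, C16, C15, C1, C2) in the 5-exo-trig mode; the secondary C14 radical combines with O2 and the hydroperoxide 17 is reduced in the flask by NaBH4. The closest known reaction type is the Co(salen)-catalysed oxygenative Ueno–Stork cyclization of bromoacetals of allylic alcohols, applied here to an alkene inside a macrocycle. C1 is controlled by C2: in the chair-like transition state the C3 branch lies pseudo-equatorial, C15 adds to the alkene face anti to C3, and C14 ends trans to C3 on the new ring (1R). C14 is controlled by C1 and by the ring conformation: with H1 eclipsing the C14–C13 bond to avoid allylic strain the macrocycle covers the face on which C2 lies, so O2 should arrive from the open face on the side of C15, which gives 14S. The step needs 5-exo rather than 6-endo addition and ring closure faster than capture of C15 by O2 or by the remote trisubstituted alkenes, which the short acetal tether on O2 and the low concentration of dissolved air secure, and it needs the epoxide to survive, which its hindered trisubstituted nature and the basic medium secure. The acetal carbon C16 forms as both epimers, which is harmless because it becomes the carbonyl carbon.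

Step 13
Reactants: 18 lactol 4-methoxybenzyl ether with free 14-OH
Product: 19 14-O-tert-butyldimethylsilyl ether of 18 (spatial arrangement unchanged; the C1 descriptor reads 1S only because silicon raises the rank of the C14 branch)
Conditions: TBSCl, imidazole, DMAP (cat.), DMF, rt to 40 °C
Reagents that add atoms: tert-butyl(chloro)dimethylsilane, CC(C)(C)[Si](C)(C)Cl
Why: Silylation protects the C14 hydroxyl so that it cannot be oxidized in step 15 and cannot take over the lactone (translactonization to O14) under the basic conditions of step 16.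

Step 14
Reactants: 19 14-O-tert-butyldimethylsilyl ether of 18
Product: 20 lactol: (1S,2S,3R,4R,14S,7E,11E)-14-(tert-butyldimethylsilyloxy)-3,4-epoxy-16-hydroxy-2,16-epoxy-17-norcembra-7,11-diene (both anomers)
Conditions: DDQ (1.5 equiv), CH2Cl2/pH 7 phosphate buffer (10:1), 0 °C to rt
Reagents that add atoms: none
Why: Oxidative cleavage of the 4-methoxybenzyl acetal (benzylic hydride abstraction by DDQ, capture of the oxocarbenium ion by water, loss of 4-methoxybenzaldehyde) should release the lactol at neutral pH, so that the epoxide, the silyl ether and the alkenes are not exposed to acid.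

Step 15
Reactants: 20 lactol
Product: 21 (1S,2S,3R,4R,14S,7E,11E)-14-(tert-butyldimethylsilyloxy)-3,4-epoxy-17-norcembra-7,11-dien-16,2-olide
Conditions: (n-Pr4N)RuO4 (5 mol%), N-methylmorpholine N-oxide (1.5 equiv), 4 Å MS, CH2Cl2, rt
Reagents that add atoms: none
Why: Ley–Griffith oxidation converts the lactol into the γ-lactone under neutral conditions, the only other oxygen function that could be oxidized (O14) being silylated.

Step 16
Reactants: 21 saturated γ-lactone
Product: 24 (1S,2S,3R,4R,14S,7E,11E)-14-(tert-butyldimethylsilyloxy)-3,4-epoxycembra-7,11,15(17)-trien-16,2-olide, via Mannich base 22 (not isolated), via methiodide 23 (not isolated)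
Conditions: LiN(i-Pr)2 (1.2 equiv), THF, −78 °C; Me2N=CH2 I (2 equiv), −78 °C to rt; then MeI (excess), rt; then sat. aq NaHCO3, rt
Reagents that add atoms: dimethyl(methylidene)ammonium iodide (Eschenmoser's salt), C=[N+](C)C.[I-]
Why: Eschenmoser methylenation: the lactone enolate, which can form only at C15, undergoes a Mannich reaction, and quaternization followed by base-induced elimination of trimethylamine installs the exocyclic C15=C17 alkene, the transient C15 stereocentre being destroyed and C1 not being acidic.

Step 17
Reactants: 24 α-methylene lactone silyl ether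
Product: 25 (1R,2S,3R,4R,14S,7E,11E)-3,4-epoxy-14-hydroxycembra-7,11,15(17)-trien-16,2-olide
Conditions: Bu4NF, AcOH (1:1), THF, 0 °C to rt
Reagents that add atoms: none
Why: Fluoride-mediated desilylation, buffered with acetic acid so that no free C14 alkoxide can add to the methylene lactone or migrate the lactone to O14, frees the secondary alcohol.

Step 18
Reactants: 25 14-hydroxy α-methylene lactone
Product: 26 (1R,2S,3R,4R,14S,7E,11E)-14-acetoxy-3,4-epoxycembra-7,11,15(17)-trien-16,2-olide (CNP0294029.1)
Conditions: Ac2O, pyridine, DMAP (cat.), CH2Cl2, 0 °C to rt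
Reagents that add atoms: acetic anhydride, CC(=O)OC(C)=O
Why: Acylation of the secondary alcohol with retention at C14 completes the target under conditions that the epoxide and the methylene lactone tolerate.

Compound list
1 | (2E,6E)-farnesol | CC(C)=CCC/C(C)=C/CC/C(C)=C/CO | starting material
2 | tert-butyldiphenylsilyl ether of farnesol | CC(C)=CCC/C(C)=C/CC/C(C)=C/CO[Si](c1ccccc1)(c1ccccc1)C(C)(C)C | intermediate
3 | (2E,6E,10E)-12-(tert-butyldiphenylsilyloxy)-2,6,10-trimethyldodeca-2,6,10-trien-1-ol | OC/C(C)=C/CC/C(C)=C/CC/C(C)=C/CO[Si](c1ccccc1)(c1ccccc1)C(C)(C)C | intermediate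
4 | (2E,6E,10E)-12-bromo-1-(tert-butyldiphenylsilyloxy)-3,7,11-trimethyldodeca-2,6,10-triene | BrC/C(C)=C/CC/C(C)=C/CC/C(C)=C/CO[Si](c1ccccc1)(c1ccccc1)C(C)(C)C | intermediate
5 | vinylmagnesium bromide | C=C[Mg]Br | starting material
6 | (2E,6E,10E)-1-(tert-butyldiphenylsilyloxy)-3,7,11-trimethyltetradeca-2,6,10,13-tetraene | C=CC/C(C)=C/CC/C(C)=C/CC/C(C)=C/CO[Si](c1ccccc1)(c1ccccc1)C(C)(C)C | intermediate
7 | (2E,6E,10E)-3,7,11-trimethyltetradeca-2,6,10,13-tetraen-1-ol | C=CC/C(C)=C/CC/C(C)=C/CC/C(C)=C/CO | intermediate
8 | (2E,6E,10E)-3,7,11-trimethyltetradeca-2,6,10,13-tetraenal | C=CC/C(C)=C/CC/C(C)=C/CC/C(C)=C/C=O | intermediate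
9 | divinylzinc | C=C[Zn]C=C | intermediate
10 | (3S,4E,8E,12E)-5,9,13-trimethylhexadeca-1,4,8,12,15-pentaen-3-ol | C=C[C@H](O)/C=C(C)/CC/C=C(C)/CC/C=C(C)/CC=C | intermediate
11 | (1S)-1-{(2R,3R)-3-[(3E,7E)-4,8-dimethylundeca-3,7,10-trien-1-yl]-3-methyloxiran-2-yl}prop-2-en-1-ol | C=C[C@H](O)[C@H]1O[C@]1(C)CC/C=C(C)/CC/C=C(C)/CC=C | intermediate
12 | (2S,3R,4R)-3,4-epoxy-15,16,17-trinorcembra-1(14)E,7E,11E-trien-2-ol | O[C@H]1/C=C/C/C(C)=C/CC/C(C)=C/CC[C@@]2(C)O[C@H]12 | intermediate
13 | 4-methoxybenzyl alcohol | COc1ccc(CO)cc1 | starting material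
14 | ethyl vinyl ether | C=COCC | starting material
15 | 4-methoxybenzyl vinyl ether | C=COCc1ccc(OC)cc1 | intermediate
16 | O2-[2-bromo-1-(4-methoxybenzyloxy)ethyl] acetal of 12 (key-step precursor, C16 epimers) | BrCC(OCc3ccc(OC)cc3)O[C@H]1/C=C/C/C(C)=C/CC/C(C)=C/CC[C@@]2(C)O[C@H]12 | intermediate
17 | C14 hydroperoxide of the cyclized lactol 4-methoxybenzyl ether | C1C(OCc3ccc(OC)cc3)O[C@H]2[C@H]1[C@@H](OO)C/C(C)=C/CC/C(C)=C/CC[C@@]1(C)O[C@H]21 | intermediate
18 | (1R,2S,3R,4R,14S)-lactol 4-methoxybenzyl ether with free 14-OH (key-step product, C16 epimers) | C1C(OCc3ccc(OC)cc3)O[C@H]2[C@H]1[C@@H](O)C/C(C)=C/CC/C(C)=C/CC[C@@]1(C)O[C@H]21 | intermediate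
19 | 14-O-tert-butyldimethylsilyl ether of 18 | C1C(OCc3ccc(OC)cc3)O[C@H]2[C@H]1[C@@H](O[Si](C)(C)C(C)(C)C)C/C(C)=C/CC/C(C)=C/CC[C@@]1(C)O[C@H]21 | intermediate
20 | 14-O-silylated lactol (C16 anomers) | C1C(O)O[C@H]2[C@H]1[C@@H](O[Si](C)(C)C(C)(C)C)C/C(C)=C/CC/C(C)=C/CC[C@@]1(C)O[C@H]21 | intermediate
21 | 14-(tert-butyldimethylsilyloxy)-3,4-epoxy-17-norcembra-7,11-dien-16,2-olide | C1C(=O)O[C@H]2[C@H]1[C@@H](O[Si](C)(C)C(C)(C)C)C/C(C)=C/CC/C(C)=C/CC[C@@]1(C)O[C@H]21 | intermediate
22 | 15-(dimethylaminomethyl) lactone (Mannich base, C15 epimers) | CN(C)CC1C(=O)O[C@H]2[C@H]1[C@@H](O[Si](C)(C)C(C)(C)C)C/C(C)=C/CC/C(C)=C/CC[C@@]1(C)O[C@H]21 | intermediate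
23 | trimethylammonium iodide of 22 (methiodide) | C[N+](C)(C)CC1C(=O)O[C@H]2[C@H]1[C@@H](O[Si](C)(C)C(C)(C)C)C/C(C)=C/CC/C(C)=C/CC[C@@]1(C)O[C@H]21.[I-] | intermediate
24 | 14-(tert-butyldimethylsilyloxy)-3,4-epoxycembra-7,11,15(17)-trien-16,2-olide | C=C1C(=O)O[C@H]2[C@H]1[C@@H](O[Si](C)(C)C(C)(C)C)C/C(C)=C/CC/C(C)=C/CC[C@@]1(C)O[C@H]21 | intermediate
25 | (1R,2S,3R,4R,14S,7E,11E)-3,4-epoxy-14-hydroxycembra-7,11,15(17)-trien-16,2-olide | C=C1C(=O)O[C@H]2[C@H]1[C@@H](O)C/C(C)=C/CC/C(C)=C/CC[C@@]1(C)O[C@H]21 | intermediate
26 | (1R,2S,3R,4R,14S,7E,11E)-14-acetoxy-3,4-epoxycembra-7,11,15(17)-trien-16,2-olide (CNP0294029.1) | C=C1C(=O)O[C@H]2[C@H]1[C@@H](OC(C)=O)C/C(C)=C/CC/C(C)=C/CC[C@@]1(C)O[C@H]21 | target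

Total step count: 18. Longest linear sequence: 17 steps (steps 1–9 and 11–18, from farnesol); step 10 is a one-step side branch.

Steps most likely to fail

Step 12. Oxygen may reach the C14 radical from the wrong face, or without preference, because the face is chosen by the conformation of the fourteen-membered ring and not by a strong local bias. The fallback sets C14 by SN2 inversion instead of by radical trapping. It sets out from 16: the cyclization is run as in step 12 and the (14R)-epimer of 18 F1 is separated; Mitsunobu esterification (4-nitrobenzoic acid, PPh3, DIAD, THF, 0 °C to rt) should give the (14S)-4-nitrobenzoate of 18 F2 with inversion, and methanolysis (K2CO3, MeOH, rt), which the acetal and the epoxide tolerate, brings the route back at 18.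

Step 9. The macrocyclization may be diverted into oligomers, or the free allylic hydroxyl may deactivate the catalyst and promote alkene migration. The fallback changes the order of ring closure and acetalization and sets out from 11: bromoacetalization with 15 and NBS (CH2Cl2, −40 to 0 °C) should give the acyclic bromoacetal of 11 F3, and ring-closing metathesis of F3 (second-generation Grubbs catalyst, 1,4-benzoquinone, CH2Cl2, 1 mM, 40 °C) should give 16 directly, where the route resumes. The bulky allylic acetal makes the catalyst load at the C14 terminus and removes the free hydroxyl. Both alkene geometries of 16 would lead to the same C14 radical in step 12.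

Step 7. The enantioselectivity may be eroded by uncatalysed addition or by poor face discrimination on the β,β-disubstituted enal. The fallback replaces asymmetric catalysis by enzymatic kinetic resolution and sets out from 8: addition of 5 (THF, −78 °C) should give the racemic dienol F4. Acylation with immobilized Candida antarctica lipase B and vinyl acetate (hexane, rt) should follow the empirical size rule for lipases (vinyl as the small group, the trisubstituted alkenyl chain as the large group), converting the (R)-enantiomer into the (R)-acetate F5 and leaving the (S)-alcohol 10, at which the route is rejoined.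

Further compounds
F1 | step 12 | (14R)-epimer of 18 | C1C(OCc3ccc(OC)cc3)O[C@H]2[C@H]1[C@H](O)C/C(C)=C/CC/C(C)=C/CC[C@@]1(C)O[C@H]21
F2 | step 12 | (14S)-4-nitrobenzoate of 18 | C1C(OCc3ccc(OC)cc3)O[C@H]2[C@H]1[C@@H](OC(=O)c4ccc(cc4)[N+](=O)[O-])C/C(C)=C/CC/C(C)=C/CC[C@@]1(C)O[C@H]21
F3 | step 9 | acyclic O2-[2-bromo-1-(4-methoxybenzyloxy)ethyl] acetal of 11 | C=C[C@H](OC(CBr)OCc1ccc(OC)cc1)[C@H]1O[C@]1(C)CC/C=C(C)/CC/C=C(C)/CC=C
F4 | step 7 | racemic (4E,8E,12E)-5,9,13-trimethylhexadeca-1,4,8,12,15-pentaen-3-ol | C=CC(O)/C=C(C)/CC/C=C(C)/CC/C=C(C)/CC=C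
F5 | step 7 | (3R,4E,8E,12E)-5,9,13-trimethylhexadeca-1,4,8,12,15-pentaen-3-yl acetate | C=C[C@@H](OC(C)=O)/C=C(C)/CC/C=C(C)/CC/C=C(C)/CC=C
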